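**Plan**

1. Retrosynthetic cuts: the C9=C10 alkene (Julia–Kocienski; dioxane aldehyde + side-chain sulfone), then the ring bond O1–C3, then O2–C6 (hydroperoxysilylation of a C6=CH2 alkene), then C4–C5 and C7–C8 (two enolate alkylations of 3-bromo-2-(bromomethyl)prop-1-ene).
2. First enabling feature: C3 carries the CH2–CO2H arm, so O1–C3–C2–C1(=O)–O is a β-oxy acid. C1–C3 are carried as an oxetan-2-one whose C3–O bond is the leaving group for the peroxide oxygen on C6; its opening frees the acid function.
3. Second enabling feature: C6 lies between two mirror-image CH2–CH(CH3) arms (C5–C4 and C7–C8), so C3–C9 is built as a meso chain and desymmetrised by a lipase.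
4. Forward order: meso chain → monoacetate → aldehyde → oxetanone ring (step 7) → silyl peroxide → 1,2-dioxane ring (step 9, lactone ring consumed) → C9 aldehyde → side chain → acid.
5. Stereochemistry: C4 and C8 from two enantiomeric oxazolidinones (absolute assignment by the lipase); C3 from an alkaloid-catalysed ketene–aldehyde cycloaddition, then inverted in the ring closure; C12 from the Rh(acac)(C2H4)2/(R)-BINAP conjugate addition; both (E)-alkenes from the boronic acid and the Julia–Kocienski step.
6. C6 has no controlling element (acyclic tertiary radical): both epimers are expected and are separated as the cyclic esters after ring closure.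

Key step: step 9

Numbering of the target used below: dioxane O1, O2, C3 (arm C2, C1 = CO2H), C4 (CH3), C5, C6 (CH3); side chain C7–C14 with methyls on C8 and C12, alkenes C9=C10 and C13=C14, phenyl on C14.

Assumption: the sense of the three catalyst-controlled steps is taken from the closest analogues (lipase hydrolysing the acetate on the (S)-methyl arm of a meso 2-methyl-branched diacetate; the quinine series giving the (R)-lactone carbon from ketene and an α-branched aldehyde; (R)-BINAP giving the (S)-ester); should one be opposite, the enzymatic acylation mode, the quinidine-derived catalyst or (S)-BINAP is used instead.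

**Route**

Step 1
Reactants: 1 (4R)-4-benzyl-3-propanoyl-1,3-oxazolidin-2-one; 2 3-bromo-2-(bromomethyl)prop-1-ene
Product: 3 (4R)-4-benzyl-3-[(2S)-4-(bromomethyl)-2-methylpent-4-enoyl]-1,3-oxazolidin-2-one
Conditions: NaN(SiMe3)2, THF, −78 → −40 °C, 2 in excess (4 equiv)
Reagents that add atoms: none
Why: Evans asymmetric alkylation, in which the chelated (Z)-sodium enolate is attacked by the allylic bromide on the face opposite the benzyl group, setting the future C4 as (S), while the excess of dibromide limits double alkylation.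

Step 2
Reactants: 3 (4R)-4-benzyl-3-[(2S)-4-(bromomethyl)-2-methylpent-4-enoyl]-1,3-oxazolidin-2-one; 4 (4S)-4-benzyl-3-propanoyl-1,3-oxazolidin-2-one
Product: 5 (4R)-4-benzyl-3-{(2S,6R)-7-[(4S)-4-benzyl-2-oxo-1,3-oxazolidin-3-yl]-2,6-dimethyl-4-methylidene-7-oxoheptanoyl}-1,3-oxazolidin-2-one (meso)
Conditions: NaN(SiMe3)2, THF, −78 → −40 °C (enolate of 4, 1.3 equiv)
Reagents that add atoms: none
Why: Second Evans alkylation with the enantiomeric auxiliary, which sets the future C8 as the mirror image of C4, so that the product should be the meso bis-imide.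

Step 3
Reactants: 5 (4R)-4-benzyl-3-{(2S,6R)-7-[(4S)-4-benzyl-2-oxo-1,3-oxazolidin-3-yl]-2,6-dimethyl-4-methylidene-7-oxoheptanoyl}-1,3-oxazolidin-2-one
Product: 6 (2R,6S)-2,6-dimethyl-4-methylideneheptane-1,7-diol (meso)
Conditions: LiBH4, MeOH, THF, 0 °C
Reagents that add atoms: none
Why: Reductive cleavage of both N-acyloxazolidinones by LiBH4 should give the primary alcohols without touching the α-stereocentres or the alkene, and both auxiliaries are recovered.

Step 4
Reactants: 6 (2R,6S)-2,6-dimethyl-4-methylideneheptane-1,7-diol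
Product: 7 (2R,6S)-2,6-dimethyl-4-methylideneheptane-1,7-diyl diacetate (meso)
Conditions: Ac2O, pyridine, 4-(dimethylamino)pyridine (cat.), CH2Cl2, rt
Reagents that add atoms: acetic anhydride, CC(=O)OC(C)=O
Why: Acylation of both primary alcohols gives the meso diacetate that the enzymatic step needs.

Step 5
Reactants: 7 (2R,6S)-2,6-dimethyl-4-methylideneheptane-1,7-diyl diacetate
Product: 8 (2R,6S)-7-hydroxy-2,6-dimethyl-4-methylideneheptyl acetate
Conditions: Pseudomonas fluorescens lipase, phosphate buffer (pH 7), rt
Reagents that add atoms: none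
Why: Enzymatic desymmetrisation of a meso diacetate, in which the lipase should hydrolyse only the acetate on the arm with the (S)-methyl centre, so that this arm becomes the ring arm (free C3–OH) and the absolute configuration of C4 and C8 is fixed in one operation.

Step 6
Reactants: 8 (2R,6S)-7-hydroxy-2,6-dimethyl-4-methylideneheptyl acetate
Product: 9 (2R,6S)-2,6-dimethyl-4-methylidene-7-oxoheptyl acetate
Conditions: Dess–Martin periodinane, CH2Cl2, 0 °C → rt
Reagents that add atoms: none
Why: Dess–Martin oxidation of the primary alcohol under near-neutral conditions should give the α-methyl aldehyde without epimerisation at C4.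

Step 7
Reactants: 9 (2R,6S)-2,6-dimethyl-4-methylidene-7-oxoheptyl acetate
Product: 10 (2R,6S)-2-methyl-4-methylidene-6-[(2R)-4-oxooxetan-2-yl]heptyl acetate
Conditions: AcCl (slow addition), iPr2NEt, O-trimethylsilylquinine (15 mol %), LiClO4, CH2Cl2/Et2O, −78 °C
Reagents that add atoms: acetyl chloride, CC(Cl)=O
Why: Catalytic asymmetric acyl halide–aldehyde cyclocondensation (Wynberg-type [2+2]), in which ketene formed in the flask is bound by the alkaloid as an ammonium enolate that adds to the lithium-activated aldehyde and lactonises, the alkaloid choosing the aldehyde face so that the lactone carbon C3 is (R), anti to the C4 methyl (catalyst control against the modest Felkin preference).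

Step 8
Reactants: 10 (2R,6S)-2-methyl-4-methylidene-6-[(2R)-4-oxooxetan-2-yl]heptyl acetate
Product: 11 (2R,4R,6S)-2,4-dimethyl-6-[(2R)-4-oxooxetan-2-yl]-4-[(triethylsilyl)peroxy]heptyl acetate
Conditions: Co(acac)2 (10 mol %), O2 (1 atm), Et3SiH, ClCH2CH2Cl, rt
Reagents that add atoms: dioxygen, O=O; triethylsilane, CC[SiH](CC)CC
Why: Mukaiyama–Isayama hydroperoxysilylation, in which hydrogen-atom transfer from a cobalt hydride (formed from Co(acac)2 and Et3SiH) to the terminal CH2 gives the tertiary C6 radical that is trapped by O2 and silylated while acetate and lactone stay inert; nothing distinguishes the two faces of this acyclic radical, so 11 should form together with its C6 epimer, and the pair is carried on and separated after step 9.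

Step 9
Reactants: 11 (2R,4R,6S)-2,4-dimethyl-6-[(2R)-4-oxooxetan-2-yl]-4-[(triethylsilyl)peroxy]heptyl acetate
Product: 14 methyl 2-[(3S,4S,6R)-6-[(2R)-3-(acetyloxy)-2-methylpropyl]-4,6-dimethyl-1,2-dioxan-3-yl]acetate, via tertiary hydroperoxide 12 (not isolated), via dioxane acid 13 (not isolated)
Conditions: CsF, DMF, 0 °C → rt; then MeI, rt
Reagents that add atoms: iodomethane, CI
Why: Proposed new method: fluoride removes the triethylsilyl group of 11 and frees the tertiary peroxide anion (12), whose terminal oxygen O1 attacks C3 of the oxetan-2-one from the side opposite the C3–O(acyl) bond, so that the strained lactone opens by alkyl–oxygen fission to the cesium carboxylate of 13, which iodomethane esterifies in the same flask. The closest known reaction types are the opening of β-lactones at the β-carbon by soft anions and by tethered oxygen nucleophiles (which gives tetrahydrofuran- and tetrahydropyran-2-acetic acids with inversion) and the ring closure of tertiary hydroperoxides onto secondary sulfonates or epoxides to 1,2-dioxanes; a peroxide oxygen has not been used to open a β-lactone in this way. The 1,2-dioxane closes in the 6-exo-tet mode through a chair in which the C4 methyl and the C6 side arm are equatorial and the C3 acetic arm is axial. C3 is the only stereocentre formed anew and it is set by inversion, so the (R)-lactone carbon from step 7 becomes (3S) with the acetate arm cis to the C4 methyl, while C4, C6 and C8 are untouched. The step needs attack at the alkyl carbon and not at the carbonyl carbon, which the tether secures (six-membered against eight-membered ring), and substitution and not elimination, which the four-membered ring secures because its C2–H bonds cannot become antiperiplanar to the breaking C3–O bond. The C6 epimer that accompanies 11 should close in the same way, and the two cyclic esters are separated here by chromatography.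

Step 10
Reactants: 14 methyl 2-[(3S,4S,6R)-6-[(2R)-3-(acetyloxy)-2-methylpropyl]-4,6-dimethyl-1,2-dioxan-3-yl]acetate
Product: 15 methyl 2-[(3S,4S,6R)-6-[(2R)-3-hydroxy-2-methylpropyl]-4,6-dimethyl-1,2-dioxan-3-yl]acetate
Conditions: K2CO3 (0.2 equiv), MeOH, 0 °C
Reagents that add atoms: none
Why: Carbonate-catalysed transesterification should remove the primary acetate as methyl acetate, the methyl ester being degenerate under methanolysis and the dialkyl peroxide stable to the weak base at 0 °C.

Step 11
Reactants: 15 methyl 2-[(3S,4S,6R)-6-[(2R)-3-hydroxy-2-methylpropyl]-4,6-dimethyl-1,2-dioxan-3-yl]acetate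
Product: 16 methyl 2-[(3S,4S,6S)-4,6-dimethyl-6-[(2R)-2-methyl-3-oxopropyl]-1,2-dioxan-3-yl]acetate (C6 unchanged in space; the descriptor changes only by priority)
Conditions: Dess–Martin periodinane, CH2Cl2, 0 °C → rt
Reagents that add atoms: none
Why: Dess–Martin oxidation gives the C9 aldehyde under neutral conditions that should neither epimerise C8 nor touch the peroxide.

Step 12
Reactants: 17 tert-butyl (2E)-but-2-enoate; 18 [(E)-2-phenylethenyl]boronic acid
Product: 19 tert-butyl (3S,4E)-3-methyl-5-phenylpent-4-enoate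
Conditions: Rh(acac)(C2H4)2 (3 mol %), (R)-BINAP (4.5 mol %), 1,4-dioxane/H2O (10:1), 100 °C
Reagents that add atoms: none
Why: Hayashi–Miyaura reaction, in which the BINAP-bound alkenylrhodium species adds to one enantioface of the (E)-enoate and so sets C12, the (E)-geometry of the boronic acid being retained in the C13=C14 alkene.

Step 13
Reactants: 19 tert-butyl (3S,4E)-3-methyl-5-phenylpent-4-enoate
Product: 20 (3S,4E)-3-methyl-5-phenylpent-4-en-1-ol
Conditions: LiAlH4, Et2O, 0 °C
Reagents that add atoms: none
Why: Hydride reduction of the ester to the primary alcohol should leave the styrenyl alkene and C12 untouched.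

Step 14
Reactants: 20 (3S,4E)-3-methyl-5-phenylpent-4-en-1-ol
Product: 21 5-{[(3S,4E)-3-methyl-5-phenylpent-4-en-1-yl]sulfanyl}-1-phenyl-1H-tetrazole
Conditions: 1-phenyl-1H-tetrazole-5-thiol, PPh3, diisopropyl azodicarboxylate, THF, 0 °C → rt
Reagents that add atoms: 1-phenyl-1H-tetrazole-5-thiol, Sc1nnnn1-c1ccccc1
Why: Mitsunobu thioetherification of the unhindered primary alcohol with the acidic heteroaryl thiol.

Step 15
Reactants: 21 5-{[(3S,4E)-3-methyl-5-phenylpent-4-en-1-yl]sulfanyl}-1-phenyl-1H-tetrazole
Product: 22 5-{[(3S,4E)-3-methyl-5-phenylpent-4-en-1-yl]sulfonyl}-1-phenyl-1H-tetrazole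
Conditions: H2O2 (30 % aq.), (NH4)6Mo7O24·4H2O (10 mol %), EtOH, 0 °C → rt
Reagents that add atoms: hydrogen peroxide, OO
Why: Molybdate-catalysed sulfide-to-sulfone oxidation, in which the peroxomolybdate should oxidise sulfur much faster than it epoxidises the disubstituted alkene.

Step 16
Reactants: 16 methyl 2-[(3S,4S,6S)-4,6-dimethyl-6-[(2R)-2-methyl-3-oxopropyl]-1,2-dioxan-3-yl]acetate; 22 5-{[(3S,4E)-3-methyl-5-phenylpent-4-en-1-yl]sulfonyl}-1-phenyl-1H-tetrazole
Product: 23 methyl 2-[(3S,4S,6R)-4,6-dimethyl-6-[(2R,3E,6S,7E)-2,6-dimethyl-8-phenylocta-3,7-dien-1-yl]-1,2-dioxan-3-yl]acetate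
Conditions: 22, KN(SiMe3)2, DME, −60 °C; then 16, −60 °C → rt
Reagents that add atoms: none
Why: Julia–Kocienski olefination, in which the metalated tetrazolyl sulfone adds to the aldehyde and the adduct collapses by Smiles rearrangement and loss of SO2 to the (E)-alkene (favoured for a primary alkyl sulfone, an α-branched aldehyde and a potassium base in DME), the addition at low temperature being faster than enolisation at C8 or attack on the peroxide.

Step 17
Reactants: 23 methyl 2-[(3S,4S,6R)-4,6-dimethyl-6-[(2R,3E,6S,7E)-2,6-dimethyl-8-phenylocta-3,7-dien-1-yl]-1,2-dioxan-3-yl]acetate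
Product: 24 2-[(3S,4S,6R)-4,6-dimethyl-6-[(2R,3E,6S,7E)-2,6-dimethyl-8-phenylocta-3,7-dien-1-yl]-1,2-dioxan-3-yl]acetic acid (target)
Conditions: LiOH, THF/H2O, 0 °C → rt; dilute HCl work-up
Reagents that add atoms: lithium hydroxide, [Li+].[OH-]
Why: Saponification of the methyl ester under mild conditions, which the hindered dialkyl peroxide, the alkenes and all stereocentres should survive.

**Compound list**

1 | (4R)-4-benzyl-3-propanoyl-1,3-oxazolidin-2-one | CCC(=O)N1[C@H](Cc2ccccc2)COC1=O | starting material
2 | 3-bromo-2-(bromomethyl)prop-1-ene | C=C(CBr)CBr | starting material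
3 | (4R)-4-benzyl-3-[(2S)-4-(bromomethyl)-2-methylpent-4-enoyl]-1,3-oxazolidin-2-one | C=C(CBr)C[C@H](C)C(=O)N1[C@H](Cc2ccccc2)COC1=O | intermediate
4 | (4S)-4-benzyl-3-propanoyl-1,3-oxazolidin-2-one | CCC(=O)N1[C@@H](Cc2ccccc2)COC1=O | starting material
5 | (4R)-4-benzyl-3-{(2S,6R)-7-[(4S)-4-benzyl-2-oxo-1,3-oxazolidin-3-yl]-2,6-dimethyl-4-methylidene-7-oxoheptanoyl}-1,3-oxazolidin-2-one (meso) | C=C(C[C@H](C)C(=O)N1[C@H](Cc2ccccc2)COC1=O)C[C@@H](C)C(=O)N1[C@@H](Cc2ccccc2)COC1=O | intermediate
6 | (2R,6S)-2,6-dimethyl-4-methylideneheptane-1,7-diol (meso) | C=C(C[C@H](C)CO)C[C@@H](C)CO | intermediate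
7 | (2R,6S)-2,6-dimethyl-4-methylideneheptane-1,7-diyl diacetate (meso) | C=C(C[C@H](C)COC(C)=O)C[C@@H](C)COC(C)=O | intermediate
8 | (2R,6S)-7-hydroxy-2,6-dimethyl-4-methylideneheptyl acetate | C=C(C[C@H](C)CO)C[C@@H](C)COC(C)=O | intermediate
9 | (2R,6S)-2,6-dimethyl-4-methylidene-7-oxoheptyl acetate | C=C(C[C@H](C)C=O)C[C@@H](C)COC(C)=O | intermediate
10 | (2R,6S)-2-methyl-4-methylidene-6-[(2R)-4-oxooxetan-2-yl]heptyl acetate | C=C(C[C@H](C)[C@H]1CC(=O)O1)C[C@@H](C)COC(C)=O | intermediate
11 | (2R,4R,6S)-2,4-dimethyl-6-[(2R)-4-oxooxetan-2-yl]-4-[(triethylsilyl)peroxy]heptyl acetate | CC(=O)OC[C@H](C)C[C@@](C)(OO[Si](CC)(CC)CC)C[C@H](C)[C@H]1CC(=O)O1 | intermediate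
12 | (2R,4R,6S)-4-hydroperoxy-2,4-dimethyl-6-[(2R)-4-oxooxetan-2-yl]heptyl acetate (formed in the flask as its cesium salt) | CC(=O)OC[C@H](C)C[C@@](C)(OO)C[C@H](C)[C@H]1CC(=O)O1 | intermediate
13 | 2-[(3S,4S,6R)-6-[(2R)-3-(acetyloxy)-2-methylpropyl]-4,6-dimethyl-1,2-dioxan-3-yl]acetic acid (formed in the flask as its cesium salt) | CC(=O)OC[C@H](C)C[C@]1(C)C[C@H](C)[C@H](CC(=O)O)OO1 | intermediate
14 | methyl 2-[(3S,4S,6R)-6-[(2R)-3-(acetyloxy)-2-methylpropyl]-4,6-dimethyl-1,2-dioxan-3-yl]acetate | CC(=O)OC[C@H](C)C[C@]1(C)C[C@H](C)[C@H](CC(=O)OC)OO1 | intermediate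
15 | methyl 2-[(3S,4S,6R)-6-[(2R)-3-hydroxy-2-methylpropyl]-4,6-dimethyl-1,2-dioxan-3-yl]acetate | OC[C@H](C)C[C@]1(C)C[C@H](C)[C@H](CC(=O)OC)OO1 | intermediate
16 | methyl 2-[(3S,4S,6S)-4,6-dimethyl-6-[(2R)-2-methyl-3-oxopropyl]-1,2-dioxan-3-yl]acetate | O=C[C@H](C)C[C@]1(C)C[C@H](C)[C@H](CC(=O)OC)OO1 | intermediate
17 | tert-butyl (2E)-but-2-enoate | C/C=C/C(=O)OC(C)(C)C | starting material
18 | [(E)-2-phenylethenyl]boronic acid | OB(O)/C=C/c1ccccc1 | starting material
19 | tert-butyl (3S,4E)-3-methyl-5-phenylpent-4-enoate | C[C@H](/C=C/c1ccccc1)CC(=O)OC(C)(C)C | intermediate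
20 | (3S,4E)-3-methyl-5-phenylpent-4-en-1-ol | C[C@H](/C=C/c1ccccc1)CCO | intermediate
21 | 5-{[(3S,4E)-3-methyl-5-phenylpent-4-en-1-yl]sulfanyl}-1-phenyl-1H-tetrazole | C[C@H](/C=C/c1ccccc1)CCSc1nnnn1-c1ccccc1 | intermediate
22 | 5-{[(3S,4E)-3-methyl-5-phenylpent-4-en-1-yl]sulfonyl}-1-phenyl-1H-tetrazole | C[C@H](/C=C/c1ccccc1)CCS(=O)(=O)c1nnnn1-c1ccccc1 | intermediate
23 | methyl 2-[(3S,4S,6R)-4,6-dimethyl-6-[(2R,3E,6S,7E)-2,6-dimethyl-8-phenylocta-3,7-dien-1-yl]-1,2-dioxan-3-yl]acetate | C[C@H](/C=C/c1ccccc1)C/C=C/[C@H](C)C[C@]1(C)C[C@H](C)[C@H](CC(=O)OC)OO1 | intermediate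
24 | 2-[(3S,4S,6R)-4,6-dimethyl-6-[(2R,3E,6S,7E)-2,6-dimethyl-8-phenylocta-3,7-dien-1-yl]-1,2-dioxan-3-yl]acetic acid | C[C@H](/C=C/c1ccccc1)C/C=C/[C@H](C)C[C@]1(C)C[C@H](C)[C@H](CC(=O)O)OO1 | target

**Step count and risks**

Total steps: 17. Longest linear sequence: 13 steps (steps 1–11, 16 and 17); the sulfone branch (steps 12–15) has 4.

Steps most likely to fail:

1. Step 9 (Proposed new method). What may go wrong: attack of the peroxide anion or of fluoride at the lactone carbonyl, or intermolecular reaction, in place of ring closure at C3.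

2. Step 7. What may go wrong: mismatched double diastereoselection (the catalyst has to override the Felkin preference of the α-methyl aldehyde) and base-induced epimerisation at C4 before the cycloaddition. Fallback from 9, returning at 10: reagent-controlled Mukaiyama aldol addition of 1-(ethylsulfanyl)-1-(trimethylsilyloxy)ethene to 9, promoted by Sn(OTf)2 and a chiral proline-derived diamine, should give S-ethyl (3R,4S,8R)-9-(acetyloxy)-3-hydroxy-4,8-dimethyl-6-methylidenenonanethioate F1 after aqueous work-up. Thiophilic activation of F1 with AgO2CCF3 in buffered MeCN, in the manner of a Masamune thioester lactonisation, then closes the oxetanone by attack of the C3 hydroxyl on the acyl carbon, with retention at C3, and gives 10.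

3. Step 8. What may go wrong: no facial selectivity in the oxygen trapping at C6, combined with poor separability of the acyclic epimers, so that half of an advanced chiral intermediate is lost late. Fallback from 7, returning at 11: the hydroperoxysilylation is moved to the meso diacetate 7, which should give (2R,4s,6S)-2,4,6-trimethyl-4-[(triethylsilyl)peroxy]heptane-1,7-diyl diacetate F2 and its 4r isomer. These are two achiral diastereomers and are separated before any enzyme, chiral catalyst or side chain is spent. Lipase hydrolysis of F2 as in step 5 should give (2R,4S,6S)-7-hydroxy-2,4,6-trimethyl-4-[(triethylsilyl)peroxy]heptyl acetate F3 with the free hydroxyl on the arm of the (S)-methyl centre. Dess–Martin oxidation of F3 should give (2R,4R,6S)-2,4,6-trimethyl-7-oxo-4-[(triethylsilyl)peroxy]heptyl acetate F4 as the aldehyde, and the cyclocondensation of step 7 applied to F4 then gives 11 as a single C6 epimer. This does not create selectivity; it moves the unselective step to the cheapest point of the route.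

**Further compounds**

F1 | step 7 | S-ethyl (3R,4S,8R)-9-(acetyloxy)-3-hydroxy-4,8-dimethyl-6-methylidenenonanethioate | C=C(C[C@H](C)[C@H](O)CC(=O)SCC)C[C@@H](C)COC(C)=O
F2 | step 8 | (2R,4s,6S)-2,4,6-trimethyl-4-[(triethylsilyl)peroxy]heptane-1,7-diyl diacetate (meso) | CC(=O)OC[C@H](C)C[C@@](C)(OO[Si](CC)(CC)CC)C[C@H](C)COC(C)=O
F3 | step 8 | (2R,4S,6S)-7-hydroxy-2,4,6-trimethyl-4-[(triethylsilyl)peroxy]heptyl acetate | CC(=O)OC[C@H](C)C[C@@](C)(OO[Si](CC)(CC)CC)C[C@H](C)CO
F4 | step 8 | (2R,4R,6S)-2,4,6-trimethyl-7-oxo-4-[(triethylsilyl)peroxy]heptyl acetate | CC(=O)OC[C@H](C)C[C@@](C)(OO[Si](CC)(CC)CC)C[C@H](C)C=O
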